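**Plan**

- Numbering: 2,3-dihydrobenzofuran O1, C2, C3, C3a, C4–C7, C7a; ring A is the benzo ring, ring B the dihydrofuran, ring C the aryl on C3, ring D its outer phenol ring, ring E the aryloxy ring on C6.
- Enabling feature: C3 carries the para-oxygenated ring C and is bonded to C3a, which lies ortho to the O1-bearing C7a of ring A. C3–C3a and O1–C2 are therefore cut together, giving a ring A phenol and a racemic ring C/D aryl propargylic acetate that supplies C3, C2 and the exocyclic carbon.
- Cuts made before that: the CH2OH oxygen (back to an exocyclic C2=CH2) and the three allyl–aryl bonds (back to aryl chlorides). Cuts made after: the C6–O diaryl ether bond, the ring C–ring D biaryl bond and the C3–alkyne bond.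
- Forward order: phenol (steps 1–3) and acetate (steps 4–7) are joined in step 8, which closes ring B, the only ring built. Hydroboration, silylation, threefold allylation and global deprotection follow.
- Stereochemistry: C3 (S) comes from ligand-controlled attack on a copper allenylidene. C2 (R) comes from hydroboration on the face opposite the C3 aryl, which gives the cis relation.

Key step: step 8

Assumption: which antipode of the P,N,N ligand leads to 3S cannot be derived from the structure alone; the route is written for the antipode that does, to be fixed in one test run (both antipodes are accessible).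

**Route**

Step 1
Reactants: 1 3-bromo-5-chloro-2-hydroxybenzaldehyde
Product: 2 3-bromo-5-chloro-2-(methoxymethoxy)benzaldehyde
Conditions: MOMCl, iPr2NEt, CH2Cl2, 0 °C to rt
Reagents that add atoms: chloromethyl methyl ether (MOMCl), COCCl
Why: O-alkylation of the acidic salicyl phenol with the reactive α-chloro ether (MOM protection) under an amine base that leaves the aldehyde alone.

Step 2
Reactants: 2 3-bromo-5-chloro-2-(methoxymethoxy)benzaldehyde; 3 4-chlorophenol
Product: 4 5-chloro-3-(4-chlorophenoxy)-2-(methoxymethoxy)benzaldehyde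
Conditions: CuI (10 mol%), N,N-dimethylglycine hydrochloride (30 mol%), Cs2CO3, dioxane, 90 °C
Reagents that add atoms: none
Why: Ullmann diaryl ether synthesis, in which amino-acid-ligated copper at 90 °C engages the C–Br bond and should leave both C–Cl bonds, the aldehyde and the MOM acetal untouched.

Step 3
Reactants: 4 5-chloro-3-(4-chlorophenoxy)-2-(methoxymethoxy)benzaldehyde
Product: 6 5-chloro-3-(4-chlorophenoxy)-2-(methoxymethoxy)phenol, via aryl formate 5 (not isolated)
Conditions: mCPBA, CH2Cl2, rt; aq. NaHCO3/Na2S2O3 wash; K2CO3 (cat.), MeOH, rt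
Reagents that add atoms: meta-chloroperbenzoic acid (mCPBA), OOC(=O)c1cccc(Cl)c1
Why: Baeyer–Villiger (Dakin-type) oxidation, in which the ortho-alkoxy aryl group migrates to oxygen to give the formate, and mild methanolysis then frees the C7a hydroxyl without harming the MOM group, the diaryl ether or the chlorides.

Step 4
Reactants: 7 3-bromo-4-hydroxybenzaldehyde; 8 (5-chloro-2-hydroxyphenyl)boronic acid
Product: 9 5'-chloro-2',6-dihydroxy-[1,1'-biphenyl]-3-carbaldehyde
Conditions: Pd(PPh3)4 (3 mol%), K2CO3, dioxane/H2O (4:1), 90 °C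
Reagents that add atoms: none
Why: Suzuki–Miyaura coupling, which tolerates free phenols and the aldehyde, while the triphenylphosphine catalyst inserts into C–Br only and keeps the ring D chloride.

Step 5
Reactants: 9 5'-chloro-2',6-dihydroxy-[1,1'-biphenyl]-3-carbaldehyde
Product: 10 5'-chloro-2',6-bis(methoxymethoxy)-[1,1'-biphenyl]-3-carbaldehyde
Conditions: MOMCl (3 equiv), iPr2NEt, CH2Cl2, 0 °C to rt
Reagents that add atoms: chloromethyl methyl ether (MOMCl), COCCl
Why: twofold O-alkylation of both phenols (MOM protection), which also installs the para donor that later stabilises the propargylic cation.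

Step 6
Reactants: 10 5'-chloro-2',6-bis(methoxymethoxy)-[1,1'-biphenyl]-3-carbaldehyde
Product: 11 racemic 1-[5'-chloro-2',6-bis(methoxymethoxy)-[1,1'-biphenyl]-3-yl]prop-2-yn-1-ol
Conditions: ethynylmagnesium bromide, THF, 0 °C; aq. NH4Cl
Reagents that add atoms: ethynylmagnesium bromide, C#C[Mg]Br
Why: Grignard 1,2-addition of the alkynyl nucleophile to the aryl aldehyde; the carbinol centre is racemic and is erased by ionisation in step 8.

Step 7
Reactants: 11 racemic 1-[5'-chloro-2',6-bis(methoxymethoxy)-[1,1'-biphenyl]-3-yl]prop-2-yn-1-ol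
Product: 12 racemic 1-[5'-chloro-2',6-bis(methoxymethoxy)-[1,1'-biphenyl]-3-yl]prop-2-yn-1-yl acetate
Conditions: Ac2O, Et3N, DMAP (cat.), CH2Cl2, 0 °C
Reagents that add atoms: acetic anhydride, CC(=O)OC(C)=O
Why: DMAP-catalysed acylation of the secondary propargylic alcohol, which installs the leaving group for copper allenylidene formation.

Step 8
Reactants: 6 5-chloro-3-(4-chlorophenoxy)-2-(methoxymethoxy)phenol; 12 racemic 1-[5'-chloro-2',6-bis(methoxymethoxy)-[1,1'-biphenyl]-3-yl]prop-2-yn-1-yl acetate
Product: 14 (3S)-4-chloro-6-(4-chlorophenoxy)-3-[5'-chloro-2',6-bis(methoxymethoxy)biphenyl-3-yl]-7-(methoxymethoxy)-2-methylidene-2,3-dihydro-1-benzofuran, via ortho-propargyl phenol 13 (not isolated)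
Conditions: Cu(MeCN)4BF4 (5 mol%), chiral tridentate ketimine P,N,N ligand [imine of 2-benzoylpyridine and 1-(2-diphenylphosphanylphenyl)ethylamine] (5.5 mol%), iPr2NEt (1.2 equiv), MeOH, −20 °C, then 0 °C to rt; filtration through Et3N-deactivated silica
Reagents that add atoms: none
Why: The monovalent copper–ligand complex and iPr2NEt turn the terminal alkyne of 12 into a copper acetylide that expels acetate to give a copper allenylidene whose cationic C3 is stabilised by the para MOM-oxy group of ring C; C3a of 6 (ortho to the free C7a hydroxyl, para to the C6 aryloxy group) attacks this carbon and rearomatisation gives 13. The closest known reaction type is the copper-catalysed asymmetric propargylic Friedel–Crafts reaction and formal [3+2] annulation of terminal propargylic esters with 2-naphthols and electron-rich phenols. Ring B then closes by 5-exo-dig addition of the C7a oxygen to the copper-activated alkyne at C2, and protodemetalation leaves the exocyclic enol ether. C3 is set by the chiral ligand, which shields one face of the planar allenylidene, so both enantiomers of 12 should converge on the 3S product. The step needs C- over O-alkylation and C3a over C5 attack: the hydroxyl is flanked by the C7 MOM ether, C5 lies between chlorine and the aryloxy group, and only the C3a adduct can cyclise. Migration of the double bond to the aromatic 2-methylbenzofuran, which would destroy C3, is held back by the weak amine base, the low temperature and the non-acidic work-up.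

Step 9
Reactants: 14 (3S)-4-chloro-6-(4-chlorophenoxy)-3-[5'-chloro-2',6-bis(methoxymethoxy)biphenyl-3-yl]-7-(methoxymethoxy)-2-methylidene-2,3-dihydro-1-benzofuran
Product: 16 [(2R,3S)-4-chloro-6-(4-chlorophenoxy)-3-[5'-chloro-2',6-bis(methoxymethoxy)biphenyl-3-yl]-7-(methoxymethoxy)-2,3-dihydro-1-benzofuran-2-yl]methanol, via B-alkyl-9-BBN adduct 15 (not isolated)
Conditions: 9-BBN (0.5 M in THF), THF, 0 °C to rt; then aq. NaOH, 30% H2O2, 0 °C
Reagents that add atoms: hydrogen peroxide, OO
Why: Hydroboration–oxidation of the 1,1-disubstituted enol ether puts boron on the terminal CH2 (steric and electronic preference) and adds syn from the face of ring B opposite the C3 aryl, so hydrogen enters C2 anti to the aryl and the CH2B, then CH2OH after oxidation with retention, ends up cis to it (2R).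

Step 10
Reactants: 16 [(2R,3S)-4-chloro-6-(4-chlorophenoxy)-3-[5'-chloro-2',6-bis(methoxymethoxy)biphenyl-3-yl]-7-(methoxymethoxy)-2,3-dihydro-1-benzofuran-2-yl]methanol
Product: 17 tert-butyl{[(2R,3S)-4-chloro-6-(4-chlorophenoxy)-3-[5'-chloro-2',6-bis(methoxymethoxy)biphenyl-3-yl]-7-(methoxymethoxy)-2,3-dihydro-1-benzofuran-2-yl]methoxy}dimethylsilane
Conditions: TBSCl, imidazole, DMF, rt
Reagents that add atoms: tert-butyldimethylsilyl chloride (TBSCl), CC(C)(C)[Si](C)(C)Cl
Why: silyl ether protection of the primary alcohol keeps a free hydroxyl (a possible hydride source) out of the palladium step and comes off together with the MOM groups in step 12.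

Step 11
Reactants: 17 tert-butyl{[(2R,3S)-4-chloro-6-(4-chlorophenoxy)-3-[5'-chloro-2',6-bis(methoxymethoxy)biphenyl-3-yl]-7-(methoxymethoxy)-2,3-dihydro-1-benzofuran-2-yl]methoxy}dimethylsilane
Product: 18 tert-butyl{[(2R,3S)-4-allyl-6-(4-allylphenoxy)-3-[5'-allyl-2',6-bis(methoxymethoxy)biphenyl-3-yl]-7-(methoxymethoxy)-2,3-dihydro-1-benzofuran-2-yl]methoxy}dimethylsilane
Conditions: allylB(pin) (4.5 equiv), Pd(OAc)2 (10 mol%), XPhos (2-dicyclohexylphosphino-2',4',6'-triisopropylbiphenyl, 20 mol%), K3PO4, THF/H2O, 65 °C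
Reagents that add atoms: allylboronic acid pinacol ester (allylB(pin)), C=CCB1OC(C)(C)C(C)(C)O1
Why: threefold Suzuki–Miyaura allyl–aryl coupling, in which the bulky electron-rich biarylphosphine lets palladium insert into unactivated and ortho-substituted aryl chlorides and the unsubstituted allylboronate transfers allyl without regiochemical ambiguity, C2 and C3 being untouched.

Step 12
Reactants: 18 tert-butyl{[(2R,3S)-4-allyl-6-(4-allylphenoxy)-3-[5'-allyl-2',6-bis(methoxymethoxy)biphenyl-3-yl]-7-(methoxymethoxy)-2,3-dihydro-1-benzofuran-2-yl]methoxy}dimethylsilane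
Product: 19 Magnolignan H, (2R,3S)-4-allyl-6-(4-allylphenoxy)-3-(5'-allyl-2',6-dihydroxybiphenyl-3-yl)-2-(hydroxymethyl)-2,3-dihydro-1-benzofuran-7-ol
Conditions: HCl (1.25 M in MeOH), THF, 40 °C
Reagents that add atoms: none
Why: acid-catalysed acetal exchange (cleavage of the three aryl MOM ethers) and methanolysis of the silyl ether under anhydrous conditions that should leave the allyl groups and the cis C2/C3 centres unchanged.

**Compound list**

1 | 3-bromo-5-chloro-2-hydroxybenzaldehyde | O=Cc1cc(Cl)cc(Br)c1O | starting material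
2 | 3-bromo-5-chloro-2-(methoxymethoxy)benzaldehyde | O=Cc1cc(Cl)cc(Br)c1OCOC | intermediate
3 | 4-chlorophenol | Oc1ccc(Cl)cc1 | starting material
4 | 5-chloro-3-(4-chlorophenoxy)-2-(methoxymethoxy)benzaldehyde | O=Cc1cc(Cl)cc(Oc2ccc(Cl)cc2)c1OCOC | intermediate
5 | 5-chloro-3-(4-chlorophenoxy)-2-(methoxymethoxy)phenyl formate | O=COc1cc(Cl)cc(Oc2ccc(Cl)cc2)c1OCOC | intermediate (not isolated)
6 | 5-chloro-3-(4-chlorophenoxy)-2-(methoxymethoxy)phenol (ring A phenol) | Oc1cc(Cl)cc(Oc2ccc(Cl)cc2)c1OCOC | intermediate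
7 | 3-bromo-4-hydroxybenzaldehyde | O=Cc1ccc(O)c(Br)c1 | starting material
8 | (5-chloro-2-hydroxyphenyl)boronic acid | OB(O)c1cc(Cl)ccc1O | starting material
9 | 5'-chloro-2',6-dihydroxy-[1,1'-biphenyl]-3-carbaldehyde | O=Cc1ccc(O)c(-c2cc(Cl)ccc2O)c1 | intermediate
10 | 5'-chloro-2',6-bis(methoxymethoxy)-[1,1'-biphenyl]-3-carbaldehyde | O=Cc1ccc(OCOC)c(-c2cc(Cl)ccc2OCOC)c1 | intermediate
11 | racemic 1-[5'-chloro-2',6-bis(methoxymethoxy)-[1,1'-biphenyl]-3-yl]prop-2-yn-1-ol | OC(C#C)c1ccc(OCOC)c(-c2cc(Cl)ccc2OCOC)c1 | intermediate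
12 | racemic 1-[5'-chloro-2',6-bis(methoxymethoxy)-[1,1'-biphenyl]-3-yl]prop-2-yn-1-yl acetate (ring C/D propargylic acetate) | CC(=O)OC(C#C)c1ccc(OCOC)c(-c2cc(Cl)ccc2OCOC)c1 | intermediate
13 | (S)-3-chloro-5-(4-chlorophenoxy)-2-{1-[5'-chloro-2',6-bis(methoxymethoxy)biphenyl-3-yl]prop-2-yn-1-yl}-6-(methoxymethoxy)phenol | C#C[C@H](c1c(Cl)cc(Oc2ccc(Cl)cc2)c(OCOC)c1O)c1ccc(OCOC)c(-c2cc(Cl)ccc2OCOC)c1 | intermediate (not isolated)
14 | (3S)-4-chloro-6-(4-chlorophenoxy)-3-[5'-chloro-2',6-bis(methoxymethoxy)biphenyl-3-yl]-7-(methoxymethoxy)-2-methylidene-2,3-dihydro-1-benzofuran | Clc1ccc(Oc2cc(Cl)c3c(c2OCOC)OC(=C)[C@H]3c2ccc(OCOC)c(-c3cc(Cl)ccc3OCOC)c2)cc1 | intermediate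
15 | B-alkyl-9-BBN adduct of 14 (boron on the exocyclic CH2, which is cis to the C3 aryl) | Clc1ccc(Oc2cc(Cl)c3c(c2OCOC)O[C@@H](CB4C5CCCC4CCC5)[C@H]3c2ccc(OCOC)c(-c3cc(Cl)ccc3OCOC)c2)cc1 | intermediate (not isolated)
16 | [(2R,3S)-4-chloro-6-(4-chlorophenoxy)-3-[5'-chloro-2',6-bis(methoxymethoxy)biphenyl-3-yl]-7-(methoxymethoxy)-2,3-dihydro-1-benzofuran-2-yl]methanol (cis) | Clc1ccc(Oc2cc(Cl)c3c(c2OCOC)O[C@@H](CO)[C@H]3c2ccc(OCOC)c(-c3cc(Cl)ccc3OCOC)c2)cc1 | intermediate
17 | TBS ether of 16, (2R,3S) | Clc1ccc(Oc2cc(Cl)c3c(c2OCOC)O[C@@H](CO[Si](C)(C)C(C)(C)C)[C@H]3c2ccc(OCOC)c(-c3cc(Cl)ccc3OCOC)c2)cc1 | intermediate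
18 | triallyl tris-MOM TBS ether, (2R,3S) | C=CCc1ccc(Oc2cc(CC=C)c3c(c2OCOC)O[C@@H](CO[Si](C)(C)C(C)(C)C)[C@H]3c2ccc(OCOC)c(-c3cc(CC=C)ccc3OCOC)c2)cc1 | intermediate
19 | Magnolignan H, (2R,3S) | C=CCc1ccc(Oc2cc(CC=C)c3c(c2O)O[C@@H](CO)[C@H]3c2ccc(O)c(-c3cc(CC=C)ccc3O)c2)cc1 | target

**Step count and risks**

Total: 12 steps. Longest linear sequence: 9 steps (steps 4–12, from 7 and 8 to 19).

Steps most likely to fail:

Step 8. The phenol may be propargylated at oxygen or at C5 instead of C3a, the ligand may discriminate the allenylidene faces poorly with this ortho-substituted phenol, or the exocyclic double bond may migrate into ring B under the amine base. Fallback: setting out from phenol 6 and propargylic alcohol 11, a Lewis-acid-catalysed propargylic Friedel–Crafts alkylation (Ca(NTf2)2/Bu4NPF6 cat., CH2Cl2, rt) is reversible at oxygen and should funnel material to carbon, giving the racemic ortho-propargyl phenol F1, a stable compound from which any C5 isomer can be removed. Preparative chromatography on a chiral stationary phase would then supply the S enantiomer 13. Ligand-free 5-exo-dig cycloisomerisation of 13 (Cu(MeCN)4BF4 cat., iPr2NEt, MeOH, 0 °C) returns to the route at 14.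

Step 9. The β-aryloxy dialkylborane 15 may eliminate the C7a aryloxide and open ring B before oxidation, or the facial bias set by the C3 aryl may be insufficient. Fallback: setting out from 14, an iridium-catalysed hydroboration with pinacolborane ([Ir(cod)Cl]2/dppe cat., HBpin, THF, rt) proceeds by metal hydride insertion from the same open face and should give the isolable, weakly Lewis-acidic pinacol boronate F2. This can be purified and checked for the cis relation, and oxidation with NaBO3·4H2O in THF/H2O returns to the route at 16.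

Step 11. One of the three chlorides, most likely the hindered one at C4, may fail to couple, or palladium hydride species may move the allyl double bonds into conjugation. Fallback: the polarity of the coupling is reversed. Setting out from 17, threefold Miyaura borylation (B2pin2, Pd2(dba)3/XPhos cat., KOAc, dioxane, 100 °C) should give the tris(pinacol boronate) F3. Allyl–aryl coupling of F3 with allyl bromide through a π-allyl palladium intermediate (Pd(PPh3)4 cat., K2CO3, THF/H2O, 60 °C) returns to the route at 18.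

**Further compounds**

F1 | step 8 | racemic 3-chloro-5-(4-chlorophenoxy)-2-{1-[5'-chloro-2',6-bis(methoxymethoxy)biphenyl-3-yl]prop-2-yn-1-yl}-6-(methoxymethoxy)phenol | C#CC(c1c(Cl)cc(Oc2ccc(Cl)cc2)c(OCOC)c1O)c1ccc(OCOC)c(-c2cc(Cl)ccc2OCOC)c1
F2 | step 9 | 2-{[(2S,3S)-4-chloro-6-(4-chlorophenoxy)-3-[5'-chloro-2',6-bis(methoxymethoxy)biphenyl-3-yl]-7-(methoxymethoxy)-2,3-dihydro-1-benzofuran-2-yl]methyl}-4,4,5,5-tetramethyl-1,3,2-dioxaborolane (cis) | Clc1ccc(Oc2cc(Cl)c3c(c2OCOC)O[C@@H](CB4OC(C)(C)C(C)(C)O4)[C@H]3c2ccc(OCOC)c(-c3cc(Cl)ccc3OCOC)c2)cc1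
F3 | step 11 | tris(pinacol boronate) of 17, with B(pin) in place of each of the three chlorines, (2R,3S) | CC1(C)OB(OC1(C)C)c1ccc(Oc2cc(B3OC(C)(C)C(C)(C)O3)c3c(c2OCOC)O[C@@H](CO[Si](C)(C)C(C)(C)C)[C@H]3c2ccc(OCOC)c(-c3cc(B4OC(C)(C)C(C)(C)O4)ccc3OCOC)c2)cc1
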